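**Plan**

- The retrosynthesis first cuts N1–C2 and N1'–C2' of both pyrrole rings at once. Each C2 holds N1, C3 and one bromine, which is the pattern left when an ortho aniline nitrogen replaces one bromine of a Br2C=C unit; C2–C3–C3'–C2' is therefore a 2,3-diaryl-1,1,4,4-tetrabromobuta-1,3-diene.
- Next the two C2=C3 bonds are cut (dibromoolefination of a 2,2'-dinitrobenzil). The diketone goes back to a diarylalkyne, and the alkyne to two Sonogashira couplings at the iodine of 4-bromo-1-iodo-2-nitrobenzene, which also supplies the C6 and C6' bromines.
- Forward order: alkyne chain, diketone, tetrabromodiene, nitro reduction, then both five-membered rings close together in the last step. The benzene rings are present from the start.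
- The target has no stereocentre, so no stereochemistry has to be set.

Key step: step 6

Remark: the target SMILES carries no stereodescriptor, so the C3–C3' axis is treated as stereochemically undefined.

**Route**

Step 1
Reactants: 1 4-bromo-1-iodo-2-nitrobenzene; 2 trimethylsilylacetylene
Product: 3 [(4-bromo-2-nitrophenyl)ethynyl]trimethylsilane
Conditions: PdCl2(PPh3)2 (cat), CuI (cat), Et3N, THF, rt
Reagents that add atoms: none
Why: Sonogashira coupling; zerovalent palladium adds much faster to the C–I bond, which the ortho nitro group activates further, than to the C–Br bond, so at room temperature only the iodide should be exchanged.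

Step 2
Reactants: 3 [(4-bromo-2-nitrophenyl)ethynyl]trimethylsilane; 1 4-bromo-1-iodo-2-nitrobenzene
Product: 5 1,2-bis(4-bromo-2-nitrophenyl)ethyne, via 4-bromo-1-ethynyl-2-nitrobenzene 4 (not isolated)
Conditions: CsF, PdCl2(PPh3)2 (cat), CuI (cat), Et3N/THF/MeOH, 40 °C, degassed
Reagents that add atoms: none
Why: Desilylative Sonogashira coupling; fluoride cleaves the C–Si bond and releases alkyne 4 slowly, and 4 is consumed at once in a second iodine-selective coupling with 1, which keeps its concentration low and should suppress Glaser-type dimerisation.

Step 3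
Reactants: 5 1,2-bis(4-bromo-2-nitrophenyl)ethyne
Product: 6 1,2-bis(4-bromo-2-nitrophenyl)ethane-1,2-dione
Conditions: RuCl3·xH2O (cat), NaIO4, CH2Cl2/MeCN/H2O, rt
Reagents that add atoms: sodium periodate, [Na+].[O-]I(=O)(=O)=O
Why: Catalytic ruthenium tetroxide oxidation of a diarylalkyne to a benzil; the oxidant adds across the triple bond in a [3+2] sense and the ruthenate ester collapses to the 1,2-diketone, while nitro groups and aryl bromides are inert to it.

Step 4
Reactants: 6 1,2-bis(4-bromo-2-nitrophenyl)ethane-1,2-dione; 7 carbon tetrabromide
Product: 9 1,1'-(1,1,4,4-tetrabromobuta-1,3-diene-2,3-diyl)bis(4-bromo-2-nitrobenzene), via 3,3-dibromo-1,2-bis(4-bromo-2-nitrophenyl)prop-2-en-1-one 8 (not isolated)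
Conditions: 7 (4 equiv) and PPh3 (8 equiv) premixed in CH2Cl2 at 0 °C, then 6, 0 °C to reflux
Reagents that add atoms: carbon tetrabromide (the second molecule of 7), BrC(Br)(Br)Br
Why: Twofold Ramirez (Wittig-type) dibromoolefination, established for aryl ketones and activated 1,2-dicarbonyl compounds; each carbonyl group takes up one CBr2 unit from its own molecule of 7 through the ylide Ph3P=CBr2, first giving enone 8 and then diene 9, and the strongly electrophilic nitroaryl ketones should offset the ortho hindrance.

Step 5
Reactants: 9 1,1'-(1,1,4,4-tetrabromobuta-1,3-diene-2,3-diyl)bis(4-bromo-2-nitrobenzene)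
Product: 10 2,2'-(1,1,4,4-tetrabromobuta-1,3-diene-2,3-diyl)bis(5-bromoaniline)
Conditions: SnCl2·2H2O, EtOH, 70 °C; aqueous NaHCO3 work-up
Reagents that add atoms: none
Why: Chemoselective electron-transfer reduction of aromatic nitro groups with SnCl2, routinely used on 2-(2,2-dibromovinyl)nitroarenes; it should leave the aryl and vinylic C–Br bonds and both alkenes untouched.

Step 6
Reactants: 10 2,2'-(1,1,4,4-tetrabromobuta-1,3-diene-2,3-diyl)bis(5-bromoaniline)
Product: 12 2,2',6,6'-tetrabromo-1H,1'H-3,3'-biindole, via 5-bromo-2-[2,2-dibromo-1-(2,6-dibromo-1H-indol-3-yl)ethenyl]aniline 11 (not isolated)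
Conditions: Pd[P(t-Bu)3]2 (10 mol%), K3PO4, toluene, 100 °C, argon, dark; chromatography on Et3N-deactivated silica
Reagents that add atoms: none
Why: Oxidative addition of zerovalent palladium to the vinylic C–Br bond cis to the aminoaryl ring puts the metal within reach of the NH2 group, which binds, loses a proton to K3PO4 and is joined to C2 by C–N reductive elimination from a six-membered azapalladacycle; the half-closed compound 11 then repeats the sequence at N1'–C2'. The closest known reaction is the palladium-catalysed Buchwald–Hartwig-type cyclisation of 2-(2,2-dibromovinyl)anilines to 2-bromoindoles, run here twice in one molecule. Each pyrrole ring closes in a formally 5-endo sense at its alkene, since N1 bonds to C2 while C2=C3 stays inside the new ring; this is possible because the bond forms by reductive elimination at the metal and not by direct nucleophilic attack. No stereocentre is created. The step needs chemoselectivity among three kinds of C–Br bond (aryl, vinylic, and C2–Br of the product) and preference for five- over six-membered ring closure; with the bulky, electron-rich P(t-Bu)3, oxidative addition to C–Br is reversible, so palladium on an aryl, a trans-vinylic or a product bromine can leave again, and only the cis-vinylic palladium can be captured by the ortho NH2. Closure onto the distal CBr2 group would need a seven-membered palladacycle and would give a non-aromatic ring, so it should not compete.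

**Compound list**

1 | 4-bromo-1-iodo-2-nitrobenzene | O=[N+]([O-])c1cc(Br)ccc1I | starting material
2 | trimethylsilylacetylene | C#C[Si](C)(C)C | starting material
3 | [(4-bromo-2-nitrophenyl)ethynyl]trimethylsilane | C[Si](C)(C)C#Cc1ccc(Br)cc1[N+](=O)[O-] | intermediate
4 | 4-bromo-1-ethynyl-2-nitrobenzene | C#Cc1ccc(Br)cc1[N+](=O)[O-] | intermediate
5 | 1,2-bis(4-bromo-2-nitrophenyl)ethyne | O=[N+]([O-])c1cc(Br)ccc1C#Cc1ccc(Br)cc1[N+](=O)[O-] | intermediate
6 | 1,2-bis(4-bromo-2-nitrophenyl)ethane-1,2-dione | O=C(C(=O)c1ccc(Br)cc1[N+](=O)[O-])c1ccc(Br)cc1[N+](=O)[O-] | intermediate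
7 | carbon tetrabromide | BrC(Br)(Br)Br | starting material
8 | 3,3-dibromo-1,2-bis(4-bromo-2-nitrophenyl)prop-2-en-1-one | O=C(C(=C(Br)Br)c1ccc(Br)cc1[N+](=O)[O-])c1ccc(Br)cc1[N+](=O)[O-] | intermediate
9 | 1,1'-(1,1,4,4-tetrabromobuta-1,3-diene-2,3-diyl)bis(4-bromo-2-nitrobenzene) | O=[N+]([O-])c1cc(Br)ccc1C(=C(Br)Br)C(=C(Br)Br)c1ccc(Br)cc1[N+](=O)[O-] | intermediate
10 | 2,2'-(1,1,4,4-tetrabromobuta-1,3-diene-2,3-diyl)bis(5-bromoaniline) | Nc1cc(Br)ccc1C(=C(Br)Br)C(=C(Br)Br)c1ccc(Br)cc1N | intermediate
11 | 5-bromo-2-[2,2-dibromo-1-(2,6-dibromo-1H-indol-3-yl)ethenyl]aniline | Nc1cc(Br)ccc1C(=C(Br)Br)c1c(Br)[nH]c2cc(Br)ccc12 | intermediate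
12 | 2,2',6,6'-tetrabromo-1H,1'H-3,3'-biindole | Brc1ccc2c(-c3c(Br)[nH]c4cc(Br)ccc34)c(Br)[nH]c2c1 | target

**Totals**

Total step count: 6. Longest linear sequence: 6 steps (1 → 3 → 5 → 6 → 9 → 10 → 12).

**Steps most likely to fail**

Step 4. The olefination may halt after the first carbonyl group, because the remaining ketone is shielded by two ortho-substituted rings and a CBr2 group. On longer heating, free phosphine may also begin to deoxygenate the nitro groups or the diketone. The fallback sets out from 6 and comes back at 9. It divides the double olefination into two single ones that are optimised separately and use differently generated carbon nucleophiles. Diketone 6 would be treated at 0 °C with only one equivalent of the ylide from 7 and PPh3, and the mono-olefin 8, which the main route does not isolate, would be isolated. Its ketone would then be olefinated with the ylide that t-BuOK releases from commercial (dibromomethyl)triphenylphosphonium bromide in toluene, preformed before 8 is added and then heated at up to 80 °C. In that medium neither free phosphine nor Ph3PBr2 is present, so the higher temperature can be used. This should give 9 and makes no compound outside the list (new compounds: none F0).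

Step 6. Oxidative addition at an aryl or distal vinylic C–Br bond may not reverse fast enough, so that hydrodebromination or oligomerisation sets in; the second closure may also stall on the crowded half-closed 11. The fallback sets out from 10 and comes back at 12. It forms the same two N–C bonds under copper catalysis after activating the nitrogen atoms, so that the metal is bound to nitrogen before it meets any C–Br bond. Diamine 10 would be sulfonylated with TsCl in pyridine to N,N'-[(1,1,4,4-tetrabromobuta-1,3-diene-2,3-diyl)bis(5-bromo-2,1-phenylene)]bis(4-methylbenzenesulfonamide) F1. CuI, N,N'-dimethylethylenediamine and K3PO4 in toluene at 90 °C (Ullmann–Goldberg-type vinylic amidation, known for N-sulfonyl 2-(2,2-dibromovinyl)anilines) should then give 2,2',6,6'-tetrabromo-1,1'-bis(4-methylbenzenesulfonyl)-1H,1'H-3,3'-biindole F2. The copper sulfonamidate can reach only the cis vinylic bromine, and aryl bromides should be inert at this temperature. Cs2CO3 in THF/MeOH at room temperature would remove both sulfonyl groups and give 12.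

Step 3. Over-oxidation may cleave the central C–C bond to give the benzoic acid, or the oxidation of a poorly soluble, electron-poor alkyne may be slow and incomplete. The fallback sets out from 1 and comes back at 6, replacing steps 1 to 3. It assembles the diketone from a two-carbon dielectrophile without passing through the alkyne. Iodine–magnesium exchange on 1 with PhMgCl in THF at −40 °C, which the ortho nitro group makes fast and which spares the bromine, would give (4-bromo-2-nitrophenyl)magnesium chloride F3. Transmetalation with CuBr·SMe2 in the presence of LiBr would give (4-bromo-2-nitrophenyl)copper F4. Half an equivalent of oxalyl chloride should then acylate twice and deliver 6 directly.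

Further compounds
F0 | step 4 | none | none
F1 | step 6 | N,N'-[(1,1,4,4-tetrabromobuta-1,3-diene-2,3-diyl)bis(5-bromo-2,1-phenylene)]bis(4-methylbenzenesulfonamide) | Cc1ccc(cc1)S(=O)(=O)Nc1cc(Br)ccc1C(=C(Br)Br)C(=C(Br)Br)c1ccc(Br)cc1NS(=O)(=O)c1ccc(C)cc1
F2 | step 6 | 2,2',6,6'-tetrabromo-1,1'-bis(4-methylbenzenesulfonyl)-1H,1'H-3,3'-biindole | Cc1ccc(cc1)S(=O)(=O)n1c(Br)c(-c2c(Br)n(S(=O)(=O)c3ccc(C)cc3)c3cc(Br)ccc23)c2ccc(Br)cc21
F3 | step 3 | (4-bromo-2-nitrophenyl)magnesium chloride | [O-][N+](=O)c1cc(Br)ccc1[Mg]Cl
F4 | step 3 | (4-bromo-2-nitrophenyl)copper | [O-][N+](=O)c1cc(Br)ccc1[Cu]
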